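**Plan**

- Retrosynthesis: cut the amide C–N bond (acid 25 from hex-5-enoic acid, pentylmagnesium bromide and acrylic acid). Take the C2–C3 oxirane and the C4 carbinol of ring A back to a C2 ketone. Then cut C1–C8 and C7–N together, and finally C1–O and C5–C6.
- Numbering (bicyclo[3.3.1]nonane): C1 carbinol bridgehead, C2–C3 oxirane, C4 carbinol, C5 bridgehead CH, C6 carbinol, C7 amide carbon, C8 CH2, C9 ketone. Ring A is C1-C2-C3-C4-C5-C9 and ring B is C1-C8-C7-C6-C5-C9.
- Enabling feature: C1 is the enol carbon of a 2-acyloxy-1,3-dione in ring A and C8 is the terminal carbon of a vinyl carbinol arm on C5. Both are nucleophilic, so one-electron oxidation at C1 can join them with C9 inside the new ring, leaving a C7 radical open to azide on the exo face.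
- Forward order: ring A is the purchased cyclohexenone, an aldol at C5 attaches C6–C8, ring B closes in step 7, the oxirane is added in step 11 and the side chain is joined in step 16.
- Stereochemistry: C5 and C6 come from a syn titanium-enolate aldol and a tartrate kinetic resolution. C1 and C7 are set in the key step, C4 by exo epoxidation and Wharton transposition, C2 and C3 by C4-hydroxyl-directed epoxidation, and the E-alkene by cross-metathesis.

Key step: step 7

Remarks: locants C1–C9 always mean the numbering above, also in monocyclic precursors, and the CIP descriptors of bicyclic compounds are given in that numbering. The kinetic resolution is assumed to follow the usual rule for 1-alken-3-ols, in which L-(+)-tartrate consumes the enantiomer that corresponds in space to the (S)-alcohol.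

**Route**

Step 1
Reactants: 1 3-ethoxycyclohex-2-en-1-one; 2 acrolein
Product: 5 racemic syn aldol (6RS)-3-ethoxy-6-[(1SR)-1-hydroxyprop-2-en-1-yl]cyclohex-2-en-1-one, via lithium dienolate 3 (not isolated), via triisopropoxytitanium dienolate 4 (not isolated)
Conditions: LiN(iPr)2, THF, −78 °C; ClTi(OiPr)3, −78 to −40 °C; acrolein, −78 °C; aq. NH4Cl
Reagents that add atoms: none
Why: Kinetic deprotonation of the vinylogous ester at the future C5 and a titanium-enolate aldol addition to the aldehyde carbonyl should favour the syn adduct, as triisopropoxytitanium enolates of cyclic ketones do whatever the enolate geometry, so the C5–C6 relative configuration is set here and the minor anti isomer is removed by chromatography.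

Step 2
Reactants: 5 racemic syn aldol
Product: 6 (6R)-3-ethoxy-6-[(1S)-1-hydroxyprop-2-en-1-yl]cyclohex-2-en-1-one
Conditions: Ti(OiPr)4 (10 mol %), L-(+)-diisopropyl tartrate (15 mol %), tBuOOH (0.6 equiv), 4 Å molecular sieves, CH2Cl2, −20 °C, to slightly more than half conversion
Reagents that add atoms: none
Why: In this Sharpless kinetic resolution of a secondary allylic alcohol the (6S,1'R) enantiomer should be epoxidised and the required (6R,1'S) alcohol left behind, which fixes the absolute configuration at C5 and C6.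

Step 3
Reactants: 6 (6R)-3-ethoxy-6-[(1S)-1-hydroxyprop-2-en-1-yl]cyclohex-2-en-1-one
Product: 7 (4R)-4-[(1S)-1-hydroxyprop-2-en-1-yl]cyclohexane-1,3-dione
Conditions: 1 M HCl, THF, 0 °C to rt
Reagents that add atoms: water, O
Why: Acid hydrolysis of a vinylogous ester (addition of water to the β-alkoxy enone and loss of ethanol) should give the 1,3-dione, which enolises between its carbonyls and so leaves the future C5 untouched; the alcohol is left free here because a silyl ether would not survive this acid.

Step 4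
Reactants: 7 (4R)-4-[(1S)-1-hydroxyprop-2-en-1-yl]cyclohexane-1,3-dione
Product: 8 (4R)-2-diazo-4-[(1S)-1-hydroxyprop-2-en-1-yl]cyclohexane-1,3-dione
Conditions: 4-acetamidobenzenesulfonyl azide, Et3N, MeCN, 0 °C to rt
Reagents that add atoms: 4-acetamidobenzenesulfonyl azide, CC(=O)Nc1ccc(cc1)S(=O)(=O)N=[N+]=[N-]
Why: Regitz diazo transfer to the acidic C2 of a cyclic 1,3-dione is reliable and the secondary alcohol does not interfere.

Step 5
Reactants: 8 (4R)-2-diazo-4-[(1S)-1-hydroxyprop-2-en-1-yl]cyclohexane-1,3-dione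
Product: 9 (4R)-4-[(1S)-1-(tert-butyldimethylsilyloxy)prop-2-en-1-yl]-2-diazocyclohexane-1,3-dione
Conditions: TBSCl, imidazole, DMF, rt
Reagents that add atoms: tert-butyl(chloro)dimethylsilane, CC(C)(C)[Si](C)(C)Cl
Why: Silylation of the secondary alcohol is placed at the diazo stage, where no enol hydroxyl competes, and it blocks intramolecular O–H insertion in the next step.

Step 6
Reactants: 9 (4R)-4-[(1S)-1-(tert-butyldimethylsilyloxy)prop-2-en-1-yl]-2-diazocyclohexane-1,3-dione
Product: 10 (4R)-2-acetoxy-4-[(1S)-1-(tert-butyldimethylsilyloxy)prop-2-en-1-yl]cyclohexane-1,3-dione (enol form)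
Conditions: Rh2(OAc)4 (2 mol %), AcOH (10 equiv), CH2Cl2, 40 °C
Reagents that add atoms: acetic acid, CC(=O)O
Why: Carbenoid O–H insertion into a carboxylic acid, which should be far faster than cyclopropanation of the remote vinyl group, puts the C1 oxygen in place as its acetate.

Step 7
Reactants: 10 (4R)-2-acetoxy-4-[(1S)-1-(tert-butyldimethylsilyloxy)prop-2-en-1-yl]cyclohexane-1,3-dione (enol form); 11 sodium azide
Product: 12 (1S,5R,6R,7S)-7-azido-6-(tert-butyldimethylsilyloxy)-2,9-dioxobicyclo[3.3.1]nonan-1-yl acetate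
Conditions: Mn(OAc)3·2H2O (2.5 equiv), NaN3 (5 equiv), degassed MeOH (0.02 M), 25 °C
Reagents that add atoms: none
Why: Mn(OAc)3 should turn the dione enol into a trivalent manganese enolate and oxidise it by one electron to the C1 radical, an electrophilic radical that adds to the terminal alkene carbon C8, and the nucleophilic secondary C7 radical so formed should then take azide from manganese by ligand transfer. The closest known reaction type is the Mn(OAc)3-mediated oxidative cyclisation of unsaturated 1,3-dicarbonyl compounds terminated by azide; an acyloxy group on the radical carbon and a bridged closure are the untried part. Ring B closes 6-endo-trig, the usual mode when the carbonyl (C9) lies inside the forming ring and the alkene is monosubstituted, whereas 5-exo closure would give a bicyclo[3.2.1]octane with a primary radical. C1 is fixed by the bridge, because the one-carbon bridge C9 forces the new C1–C8 bond onto the face of ring A that carries the C5 arm, and C7 is fixed by exo delivery of azide, the endo face of the C7 radical pointing at C3–H across the bicycle. The step needs C–C closure before azide or solvent reaches C1, which polarity should secure because azide transfer is fast only to nucleophilic alkyl radicals, and it needs C5 and C6 to keep their configuration, which the enolisation between the two carbonyls and the bridgehead position of C5 after closure secure. The syn C5–C6 relation then places the C6 silyl ether axial on ring B.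

Step 8
Reactants: 12 (1S,5R,6R,7S)-7-azido-6-(tert-butyldimethylsilyloxy)-2,9-dioxobicyclo[3.3.1]nonan-1-yl acetate
Product: 14 (1S,5R,6R,7S)-7-azido-6-(tert-butyldimethylsilyloxy)-2,9-dioxobicyclo[3.3.1]non-3-en-1-yl acetate, via trimethylsilyl enol ether 13 (not isolated)
Conditions: Me3SiOTf, Et3N, CH2Cl2, 0 °C; then Pd(OAc)2 (1.1 equiv), MeCN, rt
Reagents that add atoms: none
Why: In this Saegusa–Ito oxidation the C2 ketone can enolise only toward C3, since C1 is quaternary and C9 lies between a quaternary carbon and a bridgehead, and soft enolisation leaves the acetate alone, so Pd(OAc)2 should give the C3–C4 enone.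

Step 9
Reactants: 14 (1S,5R,6R,7S)-7-azido-6-(tert-butyldimethylsilyloxy)-2,9-dioxobicyclo[3.3.1]non-3-en-1-yl acetate
Product: 15 (1R,3S,4S,5R,6R,7S)-7-azido-6-(tert-butyldimethylsilyloxy)-3,4-epoxy-2,9-dioxobicyclo[3.3.1]nonan-1-yl acetate (exo oxirane)
Conditions: KHSO5 (as 2KHSO5·KHSO4·K2SO4), CF3COCH3, NaHCO3, MeCN–H2O, 0 °C
Reagents that add atoms: potassium peroxymonosulfate, [K+].[O-]S(=O)(=O)OO
Why: Dioxirane epoxidation of the enone with methyl(trifluoromethyl)dioxirane made in the flask is chosen over alkaline hydroperoxide because the 1-acetoxy-2,9-dione invites retro-Claisen cleavage by nucleophiles, and attack on the convex exo face of ring A (the endo face is covered by ring B) sets the C4–O bond.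

Step 10
Reactants: 15 (1R,3S,4S,5R,6R,7S)-7-azido-6-(tert-butyldimethylsilyloxy)-3,4-epoxy-2,9-dioxobicyclo[3.3.1]nonan-1-yl acetate
Product: 17 (1S,4R,5R,6R,7S)-7-azido-6-(tert-butyldimethylsilyloxy)-4-hydroxy-9-oxobicyclo[3.3.1]non-2-en-1-yl acetate, via epoxy hydrazone 16 (not isolated)
Conditions: N2H4·H2O (2 equiv), AcOH (cat.), MeOH, 0 °C to rt
Reagents that add atoms: none
Why: In this Wharton transposition the more electrophilic and less hindered C2 carbonyl of the epoxy ketone should form the hydrazone, which opens the oxirane and loses N2 to give the C2–C3 alkene with the exo C4–O bond untouched, while the C1–O bond lies in the nodal plane of the C2 π system and cannot be eliminated.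

Step 11
Reactants: 17 (1S,4R,5R,6R,7S)-7-azido-6-(tert-butyldimethylsilyloxy)-4-hydroxy-9-oxobicyclo[3.3.1]non-2-en-1-yl acetate
Product: 18 (1S,2S,3S,4S,5R,6R,7S)-7-azido-6-(tert-butyldimethylsilyloxy)-2,3-epoxy-4-hydroxy-9-oxobicyclo[3.3.1]nonan-1-yl acetate
Conditions: VO(acac)2 (5 mol %), tBuOOH (decane), CH2Cl2, 0 °C to rt
Reagents that add atoms: tert-butyl hydroperoxide, CC(C)(C)OO
Why: In this hydroxyl-directed epoxidation the pseudoaxial exo C4 hydroxyl should deliver oxygen to the same, convex face of the C2–C3 alkene, which sets C2 and C3 cis to the C4 hydroxyl.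

Step 12
Reactants: 18 (1S,2S,3S,4S,5R,6R,7S)-7-azido-6-(tert-butyldimethylsilyloxy)-2,3-epoxy-4-hydroxy-9-oxobicyclo[3.3.1]nonan-1-yl acetate
Product: 19 (1S,2S,3S,4S,5R,6R,7S)-7-azido-6-(tert-butyldimethylsilyloxy)-2,3-epoxy-1,4-dihydroxybicyclo[3.3.1]nonan-9-one
Conditions: K2CO3 (0.3 equiv), MeOH, 0 °C
Reagents that add atoms: none
Why: Base-catalysed methanolysis of the ketone-activated tertiary acetate is done while nitrogen is still an azide and C6 is silylated, so that no amine can later pick up the acetyl group and the last step can be a non-basic desilylation.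

Step 13
Reactants: 20 hex-5-enoic acid
Product: 21 N-methoxy-N-methylhex-5-enamide
Conditions: MeNHOMe·HCl, EDC·HCl, N-methylmorpholine, CH2Cl2, 0 °C to rt
Reagents that add atoms: N,O-dimethylhydroxylamine hydrochloride, CNOC.Cl
Why: Carbodiimide amide coupling gives the Weinreb amide.

Step 14
Reactants: 21 N-methoxy-N-methylhex-5-enamide; 22 pentylmagnesium bromide
Product: 23 undec-1-en-6-one
Conditions: THF, 0 °C; aq. NH4Cl
Reagents that add atoms: none
Why: In the Weinreb ketone synthesis the magnesium chelate of the tetrahedral adduct stops addition at the ketone stage.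

Step 15
Reactants: 23 undec-1-en-6-one; 24 acrylic acid
Product: 25 (2E)-7-oxododec-2-enoic acid
Conditions: second-generation Grubbs catalyst RuCl2(=CHPh)(PCy3)(SIMes) (5 mol %), acrylic acid (3 equiv), CH2Cl2, 40 °C
Reagents that add atoms: none
Why: Olefin cross-metathesis of a terminal alkene with an excess of the electron-poor acrylic acid should give the E-enoic acid selectively.

Step 16
Reactants: 19 (1S,2S,3S,4S,5R,6R,7S)-7-azido-6-(tert-butyldimethylsilyloxy)-2,3-epoxy-1,4-dihydroxybicyclo[3.3.1]nonan-9-one; 25 (2E)-7-oxododec-2-enoic acid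
Product: 27 (2E)-N-[(1S,2S,3S,4S,5R,6R,7S)-6-(tert-butyldimethylsilyloxy)-2,3-epoxy-1,4-dihydroxy-9-oxobicyclo[3.3.1]nonan-7-yl]-7-oxododec-2-enamide, via amine 26 (not isolated)
Conditions: H2 (1 atm), 10 % Pd/C, EtOAc, rt; filter; then 25, EDC·HCl, HOBt, CH2Cl2–DMF, 0 °C to rt
Reagents that add atoms: none
Why: Catalytic hydrogenation reduces the azide (19 has no alkene) and carbodiimide/HOBt amide coupling should acylate the primary amine in preference to the secondary and tertiary hydroxyls.

Step 17
Reactants: 27 (2E)-N-[(1S,2S,3S,4S,5R,6R,7S)-6-(tert-butyldimethylsilyloxy)-2,3-epoxy-1,4-dihydroxy-9-oxobicyclo[3.3.1]nonan-7-yl]-7-oxododec-2-enamide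
Product: 28 target
Conditions: HF·pyridine, pyridine, THF, 0 °C to rt
Reagents that add atoms: none
Why: Fluoride cleavage of the secondary silyl ether under pyridine-buffered, non-basic conditions should spare the oxirane, the β-hydroxy ketone and the unsaturated amide.

**Compound list**

1 | 3-ethoxycyclohex-2-en-1-one | CCOC1=CC(=O)CCC1 | starting material
2 | acrolein (prop-2-enal) | C=CC=O | starting material
3 | lithium 5-ethoxycyclohexa-1,5-dien-1-olate (lithium dienolate of 1) | [Li+].[O-]C1=CCCC(OCC)=C1 | intermediate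
4 | triisopropoxy[(5-ethoxycyclohexa-1,5-dien-1-yl)oxy]titanium | CCOC1=CC(O[Ti](OC(C)C)(OC(C)C)OC(C)C)=CCC1 | intermediate
5 | (6RS)-3-ethoxy-6-[(1SR)-1-hydroxyprop-2-en-1-yl]cyclohex-2-en-1-one, racemic syn aldol (SMILES shows one enantiomer) | CCOC1=CC(=O)[C@H](CC1)[C@@H](O)C=C | intermediate
6 | (6R)-3-ethoxy-6-[(1S)-1-hydroxyprop-2-en-1-yl]cyclohex-2-en-1-one | CCOC1=CC(=O)[C@H](CC1)[C@@H](O)C=C | intermediate
7 | (4R)-4-[(1S)-1-hydroxyprop-2-en-1-yl]cyclohexane-1,3-dione | O=C1CC(=O)[C@H](CC1)[C@@H](O)C=C | intermediate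
8 | (4R)-2-diazo-4-[(1S)-1-hydroxyprop-2-en-1-yl]cyclohexane-1,3-dione | [N-]=[N+]=C1C(=O)CC[C@H]([C@@H](O)C=C)C1=O | intermediate
9 | (4R)-4-[(1S)-1-(tert-butyldimethylsilyloxy)prop-2-en-1-yl]-2-diazocyclohexane-1,3-dione | [N-]=[N+]=C1C(=O)CC[C@H]([C@@H](O[Si](C)(C)C(C)(C)C)C=C)C1=O | intermediate
10 | (4R)-2-acetoxy-4-[(1S)-1-(tert-butyldimethylsilyloxy)prop-2-en-1-yl]cyclohexane-1,3-dione, drawn as its enol | O=C1C(OC(C)=O)=C(O)CC[C@@H]1[C@@H](O[Si](C)(C)C(C)(C)C)C=C | intermediate
11 | sodium azide | [N-]=[N+]=[N-].[Na+] | starting material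
12 | (1S,5R,6R,7S)-7-azido-6-(tert-butyldimethylsilyloxy)-2,9-dioxobicyclo[3.3.1]nonan-1-yl acetate | [N-]=[N+]=N[C@H]1C[C@@]2(OC(C)=O)C(=O)[C@H](CCC2=O)[C@H]1O[Si](C)(C)C(C)(C)C | intermediate
13 | trimethylsilyl enol ether of 12 (C2–OSiMe3, C2=C3) | [N-]=[N+]=N[C@H]1C[C@@]2(OC(C)=O)C(=O)[C@H](CC=C2O[Si](C)(C)C)[C@H]1O[Si](C)(C)C(C)(C)C | intermediate
14 | (1S,5R,6R,7S)-7-azido-6-(tert-butyldimethylsilyloxy)-2,9-dioxobicyclo[3.3.1]non-3-en-1-yl acetate | [N-]=[N+]=N[C@H]1C[C@@]2(OC(C)=O)C(=O)[C@H](C=CC2=O)[C@H]1O[Si](C)(C)C(C)(C)C | intermediate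
15 | (1R,3S,4S,5R,6R,7S)-7-azido-6-(tert-butyldimethylsilyloxy)-3,4-epoxy-2,9-dioxobicyclo[3.3.1]nonan-1-yl acetate (exo oxirane) | [N-]=[N+]=N[C@H]1C[C@@]2(OC(C)=O)C(=O)[C@H]([C@@H]3O[C@@H]3C2=O)[C@H]1O[Si](C)(C)C(C)(C)C | intermediate
16 | C2 hydrazone of 15 | [N-]=[N+]=N[C@H]1C[C@@]2(OC(C)=O)C(=O)[C@H]([C@@H]3O[C@@H]3C2=NN)[C@H]1O[Si](C)(C)C(C)(C)C | intermediate
17 | (1S,4R,5R,6R,7S)-7-azido-6-(tert-butyldimethylsilyloxy)-4-hydroxy-9-oxobicyclo[3.3.1]non-2-en-1-yl acetate (exo C4 hydroxyl) | [N-]=[N+]=N[C@H]1C[C@@]2(OC(C)=O)C(=O)[C@H]([C@H](O)C=C2)[C@H]1O[Si](C)(C)C(C)(C)C | intermediate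
18 | (1S,2S,3S,4S,5R,6R,7S)-7-azido-6-(tert-butyldimethylsilyloxy)-2,3-epoxy-4-hydroxy-9-oxobicyclo[3.3.1]nonan-1-yl acetate (exo oxirane cis to the C4 hydroxyl) | [N-]=[N+]=N[C@H]1C[C@@]2(OC(C)=O)C(=O)[C@H]([C@H](O)[C@@H]3O[C@@H]32)[C@H]1O[Si](C)(C)C(C)(C)C | intermediate
19 | (1S,2S,3S,4S,5R,6R,7S)-7-azido-6-(tert-butyldimethylsilyloxy)-2,3-epoxy-1,4-dihydroxybicyclo[3.3.1]nonan-9-one | [N-]=[N+]=N[C@H]1C[C@@]2(O)C(=O)[C@H]([C@H](O)[C@@H]3O[C@@H]32)[C@H]1O[Si](C)(C)C(C)(C)C | intermediate
20 | hex-5-enoic acid | C=CCCCC(=O)O | starting material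
21 | N-methoxy-N-methylhex-5-enamide | C=CCCCC(=O)N(C)OC | intermediate
22 | pentylmagnesium bromide | CCCCC[Mg]Br | starting material
23 | undec-1-en-6-one | C=CCCCC(=O)CCCCC | intermediate
24 | acrylic acid | C=CC(=O)O | starting material
25 | (2E)-7-oxododec-2-enoic acid | CCCCCC(=O)CCC/C=C/C(=O)O | intermediate
26 | (1S,2S,3S,4S,5R,6R,7S)-7-amino-6-(tert-butyldimethylsilyloxy)-2,3-epoxy-1,4-dihydroxybicyclo[3.3.1]nonan-9-one | N[C@H]1C[C@@]2(O)C(=O)[C@H]([C@H](O)[C@@H]3O[C@@H]32)[C@H]1O[Si](C)(C)C(C)(C)C | intermediate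
27 | (2E)-N-[(1S,2S,3S,4S,5R,6R,7S)-6-(tert-butyldimethylsilyloxy)-2,3-epoxy-1,4-dihydroxy-9-oxobicyclo[3.3.1]nonan-7-yl]-7-oxododec-2-enamide | CCCCCC(=O)CCC/C=C/C(=O)N[C@H]1C[C@@]2(O)C(=O)[C@H]([C@H](O)[C@@H]3O[C@@H]32)[C@H]1O[Si](C)(C)C(C)(C)C | intermediate
28 | (2E)-N-[(1S,2S,3S,4S,5S,6R,7S)-2,3-epoxy-1,4,6-trihydroxy-9-oxobicyclo[3.3.1]nonan-7-yl]-7-oxododec-2-enamide | CCCCCC(=O)CCC/C=C/C(=O)N[C@H]1C[C@@]2(O)C(=O)[C@H]([C@H](O)[C@@H]3O[C@@H]32)[C@H]1O | target

**Count and risks**

Total step count: 17. Longest linear sequence: 14 steps (steps 1–12, 16 and 17); steps 13–15 make the side-chain acid.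

Steps most likely to fail:

1. Step 7. Azide may be oxidised faster than the enol, or the doubly stabilised C1 radical may be captured or oxidised on before it closes ring B. Part of the azide may also reach C7 from the endo face, away from the neighbouring silyl ether. The fallback makes the same two bonds by a tin-mediated radical chain in place of a metal oxidant. It sets out from 10, which N-bromosuccinimide in CH2Cl2 at 0 °C should brominate at C1 to give (4R)-2-acetoxy-2-bromo-4-[(1S)-1-(tert-butyldimethylsilyloxy)prop-2-en-1-yl]cyclohexane-1,3-dione F1. Treatment with (Bu3Sn)2, benzenesulfonyl azide and di-tert-butyl hyponitrite in benzene at 60 °C then removes bromine, the C1 radical closes ring B 6-endo, and the C7 radical takes azide from the sulfonyl azide, which electrophilic radicals do not attack. The fallback comes back to the route at 12.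

2. Step 10. Hydrazine may condense at C9 as well as C2, cleave the C1 acetate, or the vinyl diazene may collapse unselectively. The fallback replaces the epoxy-ketone transposition (steps 8–10) by allylic C–H oxidation. It sets out from 12, which (CF3SO2)2O and 2,6-di-tert-butyl-4-methylpyridine in CH2Cl2 should convert into the C2 enol triflate (1S,5R,6R,7S)-7-azido-6-(tert-butyldimethylsilyloxy)-9-oxo-2-(trifluoromethylsulfonyloxy)bicyclo[3.3.1]non-2-en-1-yl acetate F2. Reduction with catalytic Pd(OAc)2/PPh3, HCO2H and Bu3N in DMF at 60 °C should give the alkene (1S,5R,6R,7S)-7-azido-6-(tert-butyldimethylsilyloxy)-9-oxobicyclo[3.3.1]non-2-en-1-yl acetate F3; only the catalytic amount of phosphine can be lost to the azide. Allylic hydroxylation with catalytic SeO2 and tBuOOH in CH2Cl2 can occur only at C4 and, through an ene reaction and [2,3]-shift on the exo face, should give the exo alcohol. The fallback comes back to the route at 17.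

3. Step 1. Syn selectivity may erode with the small unsaturated aldehyde, so that the wrong C5–C6 relation is carried forward and C6 ends equatorial after step 7. The fallback exchanges the closed metal-enolate transition state for an open one. It sets out from 1, which LiN(iPr)2 and Me3SiCl in THF at −78 °C should convert into [(5-ethoxycyclohexa-1,5-dien-1-yl)oxy]trimethylsilane F4. A fluoride-catalysed Mukaiyama-type aldol with acrolein (catalytic Bu4NF, THF, −78 °C, where thermal cycloaddition to the diene is negligible), followed by work-up with dilute citric acid, should give the syn adduct. The fallback comes back to the route at 5.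

Further compounds
F1 | step 7 | (4R)-2-acetoxy-2-bromo-4-[(1S)-1-(tert-butyldimethylsilyloxy)prop-2-en-1-yl]cyclohexane-1,3-dione (C2 epimers) | CC(=O)OC1(Br)C(=O)CC[C@H]([C@@H](O[Si](C)(C)C(C)(C)C)C=C)C1=O
F2 | step 10 | (1S,5R,6R,7S)-7-azido-6-(tert-butyldimethylsilyloxy)-9-oxo-2-(trifluoromethylsulfonyloxy)bicyclo[3.3.1]non-2-en-1-yl acetate | [N-]=[N+]=N[C@H]1C[C@@]2(OC(C)=O)C(=O)[C@H](CC=C2OS(=O)(=O)C(F)(F)F)[C@H]1O[Si](C)(C)C(C)(C)C
F3 | step 10 | (1S,5R,6R,7S)-7-azido-6-(tert-butyldimethylsilyloxy)-9-oxobicyclo[3.3.1]non-2-en-1-yl acetate | [N-]=[N+]=N[C@H]1C[C@@]2(OC(C)=O)C(=O)[C@H](CC=C2)[C@H]1O[Si](C)(C)C(C)(C)C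
F4 | step 1 | [(5-ethoxycyclohexa-1,5-dien-1-yl)oxy]trimethylsilane | CCOC1=CC(O[Si](C)(C)C)=CCC1
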